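## The problem

The target 25 is a hexasubstituted benzene. C1 of the central ring carries indole A (5-methoxyindol-3-yl), C4 carries indole B (5-hydroxyindol-3-yl), and C2, C3, C5 and C6 carry methoxy groups, so each aryl–aryl bond lies between two ortho oxygen substituents. There is no stereocentre, so the task is constitutional: the two halves differ only by one methyl group on the 5-oxygen, and indole A must be told from indole B by construction, not by a late statistical step. Five oxygens end as methyl ethers and one as a free phenol, so the phenolic oxygen of indole B needs a group orthogonal to methyl, and the four central oxygens must be methylated without touching either indole nitrogen. The fragile parts are the two electron-rich indoles with free N–H (acid, electrophiles, oxidants), the 5-hydroxyindole, and the tetraoxygenated central ring, which is readily oxidised once any of its oxygens is a free phenol. Making either biaryl bond on a finished tetramethoxybenzene means coupling at a carbon with two ortho substituents, twice, at two positions that are chemically equivalent. The feature that opens another way is the environment of C4: it bears indole B and sits between the oxygen-bearing carbons C3 and C5. C3–C4 therefore map onto an aryl ynol ether, and C5, C2, C1 and C6 (oxygen on C5, C2 and C6, indole A on C1) map onto a 3-aryl-2,4-dioxygenated cyclobutenone, the two partners of a cyclobutenone–ynol ether benzannulation.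

## Retrosynthesis

**End game, 25 back to 22.** The benzyl C–O bond on indole B is cut first (25 from 24), then the two O–methyl bonds on C3 and C5 (24 from resorcinol 23), then two N–Si bonds and one O–Si bond (23 from 22). Benzyl is chosen for the 5-oxygen of indole B because it survives organolithium reagents, heat, fluoride and carbonate, and leaves under neutral hydrogenolysis that touches neither the methyl ethers nor the indoles. Nothing is simplified in the skeleton here. What is gained is that 22 has exactly the oxygen pattern a benzannulation delivers: one free phenol on C5 and one silyl ether on C3. The forward steps must methylate two hindered phenols in the presence of two indole N–H groups, which the acidity gap between a phenol and an indole allows.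

**Central ring, 22 back to 9 and 17.** The bonds C4–C5 and C2–C3 are cut, and the ring bond C5–C6 is recognised as the cyclobutenone bond that opens and re-forms. The neighbouring cuts, the two aryl–aryl bonds C1–indole A and C4–indole B, would each need a cross-coupling at a di-ortho-oxygenated carbon and a way to address two equivalent halides one after the other. The chosen cut creates no bond to a hindered aromatic carbon after the ring exists. The precursors are the cyclobutenone 9 and the siloxyalkyne 17, each about half the molecule and each carrying one indole. The forward reaction has to fix the orientation of the alkyne, which the polarity of ketene and ynol ether does, and has to tolerate a fully substituted product.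

**Cyclobutenone, 9 back to 6 and 3.** The bond between indole C3 and the ring is cut, together with a 1,3-transposition of the carbonyl group. The forward reaction is the addition of the 3-lithioindole 7 (from bromide 6) to the single carbonyl of the trimethoxycyclobutenone 3, followed by acid hydrolysis of the adduct 8. The more obvious order, aryllithium onto the squarate 1 and reduction afterwards, is rejected as the main line. Hydride would attack a 3-aryl-4-methoxycyclobutenedione at the carbonyl next to the methoxy carbon and would place the aryl group alpha to the surviving carbonyl, which is the wrong isomer for the benzannulation. In the chosen order the regiochemistry is unambiguous, because 3 has only one carbonyl.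

**Four-membered ring, 3 back to 1.** One O–methyl bond (3 from carbinol 2) and one C–H bond (2 from dimethyl squarate 1) are cut. The squarate supplies all four carbons and three of the oxygens of C5, C2, C1 and C6 at the right oxidation level. The forward steps must stop the reduction at the mono-carbinol and methylate a base- and acid-sensitive alcohol.

**Siloxyalkyne, 17 back to 14, 12 and 10.** The O–Si bond and the bond between indole C3 and the alkyne are cut. The forward reaction is an ester homologation that inserts one carbon: the indolyl group migrates from the ester carbon to a carbenoid carbon to give the ynolate 16, which is silylated on oxygen. A Sonogashira-type route to an ynol ether has no simple oxygenated alkyne partner, whereas the ester 14 is one carboxylation away from bromide 12, itself made in one operation from 5-benzyloxyindole 10.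

**Bromides, 6 back to 4 (and 12 back to 10).** The N–Si and C3–Br bonds are cut. The triisopropylsilyl group is chosen because it blocks C2, holds lithium on C3 during the exchange, and leaves with fluoride together with the aryl silyl ether.

## Roads not taken

**Alternative 1:** Nenitzescu construction of indole B. The cut is N1–C7a and C3–C3a of indole B. This leaves its benzenoid ring as 1,4-benzoquinone A3 and the rest as the secondary enamine tert-butyl 3-(4-{(E)-2-[(2,4-dimethoxybenzyl)amino]ethenyl}-2,3,5,6-tetramethoxyphenyl)-5-methoxy-1H-indole-1-carboxylate A2. In the forward key step the β-carbon of A2 adds to A3, the nitrogen condenses on the neighbouring carbonyl and the pyrrole ring closes to tert-butyl 3-{4-[1-(2,4-dimethoxybenzyl)-5-hydroxy-1H-indol-3-yl]-2,3,5,6-tetramethoxyphenyl}-5-methoxy-1H-indole-1-carboxylate A1.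

- Merits: the 5-hydroxyl arrives free and is differentiated from the 5-methoxy group automatically. In this respect the road is better than the chosen plan, which spends a benzyl ether and a final hydrogenolysis on that oxygen.
- Weak points: the reaction is reliable for enamines stabilised by a β-acceptor; A2 has none, is an easily hydrolysed and easily oxidised aldehyde enamine, and meets a quinone that can simply dehydrogenate it. A2 also presupposes the hexasubstituted ring with indole A already coupled at one hindered carbon and a two-carbon aldehyde chain at the other, so the central difficulty is moved, not solved. Removing a dimethoxybenzyl group from an indole nitrogen needs strong acid or an oxidant, in the presence of a 5-hydroxyindole.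
- Comparison: the chosen plan pays one extra oxygen protecting group, but it forms the crowded ring and both aryl bonds in one convergent step, whereas this road is linear.

**Alternative 2:** biomimetic dimerisation. The cut is C3–C4 and C6–C1, each a Claisen acylation. Two molecules of methyl 3-(5-benzyloxy-1H-indol-3-yl)-2-oxopropanoate A5 condense under excess alkoxide base to 2,5-bis(5-benzyloxy-1H-indol-3-yl)-3,6-dihydroxy-1,4-benzoquinone A4.

- Merits: this is the shortest conceivable assembly. All six ring carbons, all four oxygens and both aryl bonds arise in one operation from an easily made pyruvate, with no hindered coupling. In step count it is clearly better than the chosen plan.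
- Weak points: homodimerisation gives two identical indoles, whereas the target needs methoxy on one and hydroxyl on the other. A crossed condensation of two different pyruvates would give a statistical mixture of three closely similar quinones. Desymmetrising A4 later means monofunctionalising two remote, equivalent oxygens. The quinone must also be reduced and O-methylated four times beside free N–H groups.
- Comparison: for a symmetrical congener this would be the route of choice. Against its brevity the chosen plan sets the fact that each indole arrives in a different partner, so the unsymmetry costs nothing.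

**Alternative 3:** twofold reductive cyclisation. The cut is N1–C7a in both indoles. The precursor is 1-[(E)-1-(4-benzyloxyphenyl)-2-nitroethenyl]-2,3,5,6-tetramethoxy-4-[(E)-1-(4-methoxyphenyl)-2-nitroethenyl]benzene A7. Under carbon monoxide with a Pd(OAc)2/1,10-phenanthroline catalyst it would be deoxygenated at both nitro groups and closed to 5-benzyloxy-3-[2,3,5,6-tetramethoxy-4-(5-methoxy-1H-indol-3-yl)phenyl]-1H-indole A6, which is identical with 24 of the chosen route.

- Merits: both pyrrole rings form in one step, no nitrogen protecting group is needed at any stage, and the central ring can be bought as a tetramethoxybenzene. Freedom from N-protection is a real advantage over the three silyl groups of the chosen plan.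
- Weak points: A7 needs two 1,1-diaryl-2-nitroethene units, each on a carbon with two ortho methoxy groups. The diaryl ketones from which they would come are among the least reactive carbonyl compounds towards nitromethane condensation, and the central ring would have to be acylated twice with two different aroyl groups. Only the isomer with the nitro group syn to the alkoxyphenyl ring can close onto it, and two C–H aminations must both succeed in one molecule under forcing conditions.
- Comparison: both roads end one step from the target. The chosen plan needs more steps on the cyclobutenone side but builds the crowded positions while the ring forms, instead of functionalising them afterwards.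

Key step: step 8

Remark on the chemistry: the central ring is numbered C1 (indole A) to C6 as in the target. Compounds 2, 3, 8, 9, 19 and 21 are racemic (8 also a diastereomer mixture), which has no consequence because every sp3 ring carbon ends as an aromatic carbon.

## Route

Step 1
Reactants: 1 dimethyl squarate
Product: 2 4-hydroxy-2,3-dimethoxycyclobut-2-en-1-one (racemic)
Conditions: LiAlH(OtBu)3, THF, −78 → −20 °C; aq. potassium sodium tartrate, pH 7
Reagents that add atoms: none
Why: 1,2-Hydride reduction of one squarate carbonyl with a bulky alkoxyaluminium hydride; it should stop at the mono-carbinol because the remaining carbonyl is a vinylogous ester and the ring then carries an aluminium alkoxide.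

Step 2
Reactants: 2 4-hydroxy-2,3-dimethoxycyclobut-2-en-1-one
Product: 3 2,3,4-trimethoxycyclobut-2-en-1-one (racemic)
Conditions: Ag2O, MeI, MeCN, 25 °C, dark
Reagents that add atoms: iodomethane, CI
Why: Silver oxide-mediated Williamson O-methylation runs under nearly neutral conditions, as is usual for 4-hydroxycyclobutenones, which tolerate neither alkoxide bases nor acid; the carbinol carbon cannot enolise because that would give a cyclobutadiene.

Step 3
Reactants: 4 5-methoxyindole
Product: 6 3-bromo-5-methoxy-1-(triisopropylsilyl)-1H-indole, via 5-methoxy-1-(triisopropylsilyl)indole 5 (not isolated)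
Conditions: n-BuLi, THF, −78 °C; TIPSOTf, −78 → 0 °C; then NBS, −78 °C
Reagents that add atoms: triisopropylsilyl trifluoromethanesulfonate, CC(C)[Si](OS(=O)(=O)C(F)(F)F)(C(C)C)C(C)C; N-bromosuccinimide, O=C1CCC(=O)N1Br
Why: N-Lithiation and N-silylation, then electrophilic bromination at C3, the most nucleophilic position of an N-silylindole; the one-flask silylation–bromination is standard for 1-silyl-3-bromoindoles, and the bulky silyl group shields C2.

Step 4
Reactants: 6 3-bromo-5-methoxy-1-(triisopropylsilyl)-1H-indole; 3 2,3,4-trimethoxycyclobut-2-en-1-one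
Product: 9 2,4-dimethoxy-3-[5-methoxy-1-(triisopropylsilyl)-1H-indol-3-yl]cyclobut-2-en-1-one (racemic), via 3-lithio-5-methoxy-1-(triisopropylsilyl)indole 7 (not isolated), via lithium cyclobutenolate adduct 8 (not isolated)
Conditions: t-BuLi (2.0 equiv), THF, −78 °C; add 3, −78 °C; then 1 M HCl, −78 → 0 °C
Reagents that add atoms: water, O
Why: Bromine–lithium exchange gives the 3-lithioindole, held on C3 by the N-silyl group, which adds 1,2 to the only, non-enolisable carbonyl of 3; acid ionises the indolyl carbinol to a methoxy-stabilised allyl cation, water adds at the methoxy-bearing terminus and methanol is lost, a Stork–Danheiser-type addition and carbonyl transposition as used for 3-substituted cyclobutenones and squarate adducts.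

Step 5
Reactants: 10 5-benzyloxyindole
Product: 12 5-benzyloxy-3-bromo-1-(triisopropylsilyl)-1H-indole, via 5-benzyloxy-1-(triisopropylsilyl)indole 11 (not isolated)
Conditions: n-BuLi, THF, −78 °C; TIPSOTf, −78 → 0 °C; then NBS, −78 °C
Reagents that add atoms: triisopropylsilyl trifluoromethanesulfonate, CC(C)[Si](OS(=O)(=O)C(F)(F)F)(C(C)C)C(C)C; N-bromosuccinimide, O=C1CCC(=O)N1Br
Why: The same N-silylation and C3 bromination as in step 3; the benzyl ether is inert to one equivalent of n-BuLi at −78 °C because the N–H proton is removed first.

Step 6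
Reactants: 12 5-benzyloxy-3-bromo-1-(triisopropylsilyl)-1H-indole
Product: 14 ethyl 5-benzyloxy-1-(triisopropylsilyl)-1H-indole-3-carboxylate, via 5-benzyloxy-3-lithio-1-(triisopropylsilyl)indole 13 (not isolated)
Conditions: t-BuLi (2.0 equiv), THF, −78 °C; cannulate into ClCO2Et, −78 → 0 °C
Reagents that add atoms: ethyl chloroformate, CCOC(=O)Cl
Why: Bromine–lithium exchange followed by C-acylation with a chloroformate, a standard trapping of 3-lithio-1-silylindoles; inverse addition keeps the ester from reacting with a second aryllithium.

Step 7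
Reactants: 14 ethyl 5-benzyloxy-1-(triisopropylsilyl)-1H-indole-3-carboxylate
Product: 17 5-benzyloxy-1-(triisopropylsilyl)-3-[(triisopropylsilyloxy)ethynyl]-1H-indole, via lithium dibromoenolate 15 (not isolated), via lithium ynolate 16 (not isolated)
Conditions: CH2Br2, lithium 2,2,6,6-tetramethylpiperidide, THF, −78 °C; LiN(SiMe3)2, −78 → −20 °C; n-BuLi, −78 → 25 °C; TIPSOTf (2.2 equiv), −78 → 0 °C
Reagents that add atoms: dibromomethane, BrCBr; triisopropylsilyl trifluoromethanesulfonate, CC(C)[Si](OS(=O)(=O)C(F)(F)F)(C(C)C)C(C)C
Why: Kowalski ester homologation stopped at the ynolate: LiCHBr2 adds to the ester, the dibromoketone is enolised, bromine–lithium exchange gives a carbenoid and the indolyl group migrates with loss of LiBr; the hard, bulky silyl triflate then silylates the ynolate on oxygen, the second equivalent being consumed by the ethoxide released.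

Step 8
Reactants: 9 2,4-dimethoxy-3-[5-methoxy-1-(triisopropylsilyl)-1H-indol-3-yl]cyclobut-2-en-1-one; 17 5-benzyloxy-1-(triisopropylsilyl)-3-[(triisopropylsilyloxy)ethynyl]-1H-indole
Product: 22 2-[5-benzyloxy-1-(triisopropylsilyl)-1H-indol-3-yl]-4,6-dimethoxy-5-[5-methoxy-1-(triisopropylsilyl)-1H-indol-3-yl]-3-(triisopropylsilyloxy)phenol, via vinylketene 18 (not isolated), via 4-vinylcyclobutenone 19 (not isolated), via dienylketene 20 (not isolated), via cyclohexa-2,4-dienone 21 (not isolated)
Conditions: 17 (1.3 equiv), degassed toluene (0.1 M), 80 °C then 110 °C, sealed tube, Ar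
Reagents that add atoms: none
Why: This is a Danheiser benzannulation of a cyclobutenone with a siloxyalkyne, the closest known reaction type. Heating opens 9 in a conrotatory four-electron step to vinylketene 18, the methoxy group on the sp3 carbon turning outward. The electrophilic ketene carbon (C5 of the target) bonds to the aryl-bearing alkyne carbon of 17 (C4), the nucleophilic carbon β to the siloxy oxygen, and the ketene α-carbon (C2) bonds to the oxygen-bearing alkyne carbon (C3); this polarity match places indole B para to indole A and is the only regiochemical decision of the synthesis. The 4-vinylcyclobutenone 19 opens again, and because the methoxy group on its sp3 carbon is the better donor and rotates outward, the vinyl group turns inward and dienylketene 20 has the Z geometry about C3=C2 that closure needs. Dienylketene 20 closes the central ring by a thermal disrotatory six-electron electrocyclisation that re-forms C5–C6, and cyclohexadienone 21 tautomerises to phenol 22. No stereocentre remains, since the sp3 centres of 9, 19 and 21 all end as aromatic carbons. Indole A sits on C3 of the cyclobutenone, where its ring cannot take part in a six-electron closure with the ketene as a 4-aryl group would, and the bulky N-silyl groups keep both indole C2 positions from acting as nucleophiles. The phenol formed is flanked by an indolyl and a methoxy group, which should suppress its acylation by a second ketene.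

Step 9
Reactants: 22 2-[5-benzyloxy-1-(triisopropylsilyl)-1H-indol-3-yl]-4,6-dimethoxy-5-[5-methoxy-1-(triisopropylsilyl)-1H-indol-3-yl]-3-(triisopropylsilyloxy)phenol
Product: 23 2-(5-benzyloxy-1H-indol-3-yl)-4,6-dimethoxy-5-(5-methoxy-1H-indol-3-yl)benzene-1,3-diol
Conditions: TBAF (3.5 equiv), THF, 0 → 25 °C, Ar; pH 7 buffer
Reagents that add atoms: none
Why: Fluoride cleaves the aryl O–Si bond and both indole N–Si bonds in one operation; benzyl and methyl ethers are inert, and air is excluded because the resorcinol is electron-rich.

Step 10
Reactants: 23 2-(5-benzyloxy-1H-indol-3-yl)-4,6-dimethoxy-5-(5-methoxy-1H-indol-3-yl)benzene-1,3-diol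
Product: 24 5-benzyloxy-3-[2,3,5,6-tetramethoxy-4-(5-methoxy-1H-indol-3-yl)phenyl]-1H-indole
Conditions: K2CO3, MeI, acetone, 50 °C, Ar
Reagents that add atoms: iodomethane, CI
Why: Williamson O-methylation; carbonate deprotonates the phenols (pKa about 10) but not the indole N–H (pKa about 17), so methylation should stay on oxygen, and methyl iodide is small enough for the di-ortho-substituted phenoxides.

Step 11
Reactants: 24 5-benzyloxy-3-[2,3,5,6-tetramethoxy-4-(5-methoxy-1H-indol-3-yl)phenyl]-1H-indole
Product: 25 3-[2,3,5,6-tetramethoxy-4-(5-methoxy-1H-indol-3-yl)phenyl]-1H-indol-5-ol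
Conditions: H2 (1 atm), 10% Pd/C, EtOAc–MeOH, 25 °C
Reagents that add atoms: none
Why: Hydrogenolysis of the benzyl aryl ether over palladium on carbon under neutral conditions leaves the methyl ethers and both indole rings untouched and frees the 5-hydroxyl of indole B.

## Compound list

1 | dimethyl squarate (3,4-dimethoxycyclobut-3-ene-1,2-dione) | COC1=C(OC)C(=O)C1=O | starting material
2 | 4-hydroxy-2,3-dimethoxycyclobut-2-en-1-one (racemic) | COC1=C(OC)C(O)C1=O | intermediate
3 | 2,3,4-trimethoxycyclobut-2-en-1-one (racemic) | COC1=C(OC)C(OC)C1=O | intermediate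
4 | 5-methoxyindole | COc1ccc2[nH]ccc2c1 | starting material
5 | 5-methoxy-1-(triisopropylsilyl)-1H-indole (not isolated) | COc1ccc2c(c1)ccn2[Si](C(C)C)(C(C)C)C(C)C | intermediate
6 | 3-bromo-5-methoxy-1-(triisopropylsilyl)-1H-indole | COc1ccc2c(c1)c(Br)cn2[Si](C(C)C)(C(C)C)C(C)C | intermediate
7 | 3-lithio-5-methoxy-1-(triisopropylsilyl)-1H-indole (not isolated) | COc1ccc2c(c1)c([Li])cn2[Si](C(C)C)(C(C)C)C(C)C | intermediate
8 | lithium 2,3,4-trimethoxy-1-[5-methoxy-1-(triisopropylsilyl)-1H-indol-3-yl]cyclobut-2-en-1-olate (racemic diastereomer mixture, not isolated) | [Li]OC1(c2cn([Si](C(C)C)(C(C)C)C(C)C)c3ccc(OC)cc23)C(OC)=C(OC)C1OC | intermediate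
9 | 2,4-dimethoxy-3-[5-methoxy-1-(triisopropylsilyl)-1H-indol-3-yl]cyclobut-2-en-1-one (racemic) | O=C1C(OC)=C(c2cn([Si](C(C)C)(C(C)C)C(C)C)c3ccc(OC)cc23)C1OC | intermediate
10 | 5-benzyloxyindole | c1ccc(COc2ccc3[nH]ccc3c2)cc1 | starting material
11 | 5-benzyloxy-1-(triisopropylsilyl)-1H-indole (not isolated) | CC(C)[Si](C(C)C)(C(C)C)n1ccc2cc(OCc3ccccc3)ccc21 | intermediate
12 | 5-benzyloxy-3-bromo-1-(triisopropylsilyl)-1H-indole | CC(C)[Si](C(C)C)(C(C)C)n1cc(Br)c2cc(OCc3ccccc3)ccc21 | intermediate
13 | 5-benzyloxy-3-lithio-1-(triisopropylsilyl)-1H-indole (not isolated) | CC(C)[Si](C(C)C)(C(C)C)n1cc([Li])c2cc(OCc3ccccc3)ccc21 | intermediate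
14 | ethyl 5-benzyloxy-1-(triisopropylsilyl)-1H-indole-3-carboxylate | CCOC(=O)c1cn([Si](C(C)C)(C(C)C)C(C)C)c2ccc(OCc3ccccc3)cc12 | intermediate
15 | lithium 1-[5-benzyloxy-1-(triisopropylsilyl)-1H-indol-3-yl]-2,2-dibromoethen-1-olate (not isolated) | [Li]OC(=C(Br)Br)c1cn([Si](C(C)C)(C(C)C)C(C)C)c2ccc(OCc3ccccc3)cc12 | intermediate
16 | lithium 2-[5-benzyloxy-1-(triisopropylsilyl)-1H-indol-3-yl]ethyn-1-olate (not isolated) | [Li]OC#Cc1cn([Si](C(C)C)(C(C)C)C(C)C)c2ccc(OCc3ccccc3)cc12 | intermediate
17 | 5-benzyloxy-1-(triisopropylsilyl)-3-[(triisopropylsilyloxy)ethynyl]-1H-indole | CC(C)[Si](C(C)C)(C(C)C)OC#Cc1cn([Si](C(C)C)(C(C)C)C(C)C)c2ccc(OCc3ccccc3)cc12 | intermediate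
18 | (3E)-2,4-dimethoxy-3-[5-methoxy-1-(triisopropylsilyl)-1H-indol-3-yl]buta-1,3-dien-1-one (vinylketene, not isolated) | O=C=C(OC)/C(c1cn([Si](C(C)C)(C(C)C)C(C)C)c2ccc(OC)cc12)=C/OC | intermediate
19 | 2-[5-benzyloxy-1-(triisopropylsilyl)-1H-indol-3-yl]-4-methoxy-4-{(E)-2-methoxy-1-[5-methoxy-1-(triisopropylsilyl)-1H-indol-3-yl]ethenyl}-3-(triisopropylsilyloxy)cyclobut-2-en-1-one (racemic, not isolated) | O=C1C(c2cn([Si](C(C)C)(C(C)C)C(C)C)c3ccc(OCc4ccccc4)cc23)=C(O[Si](C(C)C)(C(C)C)C(C)C)C1(OC)/C(c1cn([Si](C(C)C)(C(C)C)C(C)C)c2ccc(OC)cc12)=C/OC | intermediate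
20 | (3Z,5E)-2-[5-benzyloxy-1-(triisopropylsilyl)-1H-indol-3-yl]-4,6-dimethoxy-5-[5-methoxy-1-(triisopropylsilyl)-1H-indol-3-yl]-3-(triisopropylsilyloxy)hexa-1,3,5-trien-1-one (dienylketene, not isolated) | O=C=C(c1cn([Si](C(C)C)(C(C)C)C(C)C)c2ccc(OCc3ccccc3)cc12)/C(O[Si](C(C)C)(C(C)C)C(C)C)=C(OC)\C(c1cn([Si](C(C)C)(C(C)C)C(C)C)c2ccc(OC)cc12)=C\OC | intermediate
21 | 2-[5-benzyloxy-1-(triisopropylsilyl)-1H-indol-3-yl]-4,6-dimethoxy-5-[5-methoxy-1-(triisopropylsilyl)-1H-indol-3-yl]-3-(triisopropylsilyloxy)cyclohexa-2,4-dien-1-one (racemic, not isolated) | O=C1C(c2cn([Si](C(C)C)(C(C)C)C(C)C)c3ccc(OCc4ccccc4)cc23)=C(O[Si](C(C)C)(C(C)C)C(C)C)C(OC)=C(c2cn([Si](C(C)C)(C(C)C)C(C)C)c3ccc(OC)cc23)C1OC | intermediate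
22 | 2-[5-benzyloxy-1-(triisopropylsilyl)-1H-indol-3-yl]-4,6-dimethoxy-5-[5-methoxy-1-(triisopropylsilyl)-1H-indol-3-yl]-3-(triisopropylsilyloxy)phenol | Oc1c(-c2cn([Si](C(C)C)(C(C)C)C(C)C)c3ccc(OCc4ccccc4)cc23)c(O[Si](C(C)C)(C(C)C)C(C)C)c(OC)c(-c2cn([Si](C(C)C)(C(C)C)C(C)C)c3ccc(OC)cc23)c1OC | intermediate
23 | 2-(5-benzyloxy-1H-indol-3-yl)-4,6-dimethoxy-5-(5-methoxy-1H-indol-3-yl)benzene-1,3-diol | Oc1c(-c2c[nH]c3ccc(OCc4ccccc4)cc23)c(O)c(OC)c(-c2c[nH]c3ccc(OC)cc23)c1OC | intermediate
24 | 5-benzyloxy-3-[2,3,5,6-tetramethoxy-4-(5-methoxy-1H-indol-3-yl)phenyl]-1H-indole | COc1ccc2[nH]cc(-c3c(OC)c(OC)c(-c4c[nH]c5ccc(OCc6ccccc6)cc45)c(OC)c3OC)c2c1 | intermediate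
25 | 3-[2,3,5,6-tetramethoxy-4-(5-methoxy-1H-indol-3-yl)phenyl]-1H-indol-5-ol | COc1ccc2[nH]cc(-c3c(OC)c(OC)c(-c4c[nH]c5ccc(O)cc45)c(OC)c3OC)c2c1 | target

## Step count and risks

Total: 11 steps. Longest linear sequence: 7 steps (steps 1, 2, 4, 8, 9, 10, 11 from dimethyl squarate 1, or steps 5, 6, 7, 8, 9, 10, 11 from 5-benzyloxyindole 10).

**Step 8 (key step).** The most likely failure is that the [2+2] cycloaddition between the disubstituted methoxy(vinyl)ketene 18 and the internal, aryl-substituted siloxyalkyne 17 is slowed by steric compression. The ketene would then revert to 9, dimerise or decompose, or the cascade would stall at 19 because the crowded dienylketene closes slowly. Acylation of the product phenol by a second ketene is a lesser concern.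

Fallback: the central ring is taken from a quinone and the two indoles are attached one after the other by acid-promoted conjugate addition, the known way to unsymmetrical bis(indolyl)benzoquinones. It sets out from 5-methoxyindole 4 and 5-benzyloxyindole 10 and returns to the route at 24.
- 4 is added to commercial 2,5-dichloro-1,4-benzoquinone under acid catalysis and the hydroquinone adduct is reoxidised with DDQ to 2,5-dichloro-3-(5-methoxy-1H-indol-3-yl)-1,4-benzoquinone F1.
- The same addition and oxidation with 10 gives 2-(5-benzyloxy-1H-indol-3-yl)-3,6-dichloro-5-(5-methoxy-1H-indol-3-yl)-1,4-benzoquinone F2.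
- NaOMe in methanol replaces both vinylogous acid chlorides to give 2-(5-benzyloxy-1H-indol-3-yl)-3,6-dimethoxy-5-(5-methoxy-1H-indol-3-yl)-1,4-benzoquinone F3.
- Na2S2O4 reduces F3 to 2-(5-benzyloxy-1H-indol-3-yl)-3,6-dimethoxy-5-(5-methoxy-1H-indol-3-yl)benzene-1,4-diol F4, which is methylated with K2CO3 and MeI as in step 10 to give 24.

The convergent ring construction is given up, but the differentiation of the two indoles and the last step are kept.

**Step 4.** The cyclobutenolate 8 may be lost through oxyanion-accelerated ring opening before the acid quench, and the small, densely oxygenated cyclobutenones 2 and 3 that feed this step may be too labile to handle.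

Fallback: the order of arylation and reduction is reversed, so that the first step is the robust addition of an aryllithium to a squarate. It sets out from 1 and 6 and returns at 9.
- 6 is lithiated with t-BuLi and added to 1 at −78 °C to give 4-hydroxy-2,3-dimethoxy-4-[5-methoxy-1-(triisopropylsilyl)-1H-indol-3-yl]cyclobut-2-en-1-one F5.
- i-Bu2AlH at −78 °C reduces the remaining carbonyl to 2,3-dimethoxy-1-[5-methoxy-1-(triisopropylsilyl)-1H-indol-3-yl]cyclobut-2-ene-1,4-diol F6.
- Dilute acid ionises the tertiary indolyl carbinol in preference to the secondary one and, after addition of water and loss of methanol, gives 4-hydroxy-2-methoxy-3-[5-methoxy-1-(triisopropylsilyl)-1H-indol-3-yl]cyclobut-2-en-1-one F7.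
- Ag2O and MeI methylate F7 to 9.

The price is a selectivity question in the ionisation, which the main route does not have.

**Step 7.** The ester of an indole-3-carboxylate is a vinylogous carbamate, so the addition of LiCHBr2 may be slow. The excess alkyllithium used afterwards may also metalate the benzylic position of the benzyl ether while the mixture warms for the rearrangement.

Fallback: the ynolate is made by oxidising an acetylide instead of homologating an ester. It sets out from 12 and returns at 17 through the ynolate 16.
- 12 is lithiated with t-BuLi and formylated with DMF to 5-benzyloxy-1-(triisopropylsilyl)-1H-indole-3-carbaldehyde F8.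
- CBr4 and PPh3 (Corey–Fuchs) give 5-benzyloxy-3-(2,2-dibromoethenyl)-1-(triisopropylsilyl)-1H-indole F9.
- n-BuLi (2 equiv) at −78 °C gives lithium [5-benzyloxy-1-(triisopropylsilyl)-1H-indol-3-yl]acetylide F10.
- Lithium tert-butyl peroxide (from t-BuOOH and LiN(SiMe3)2) oxidises F10 to 16, which TIPSOTf silylates to 17.

**Step 9.** The bis-phenoxide formed under fluoride is very electron-rich and may be oxidised during the reaction or work-up. The aryl silyl ether between an indolyl and a methoxy group may also cleave more slowly than the N-silyl groups.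

Fallback: the two central oxygens are methylated one at a time, so that never more than one is a free phenoxide. It sets out from 22 and returns at 24.
- K2CO3 and MeI in DMF methylate the free phenol of 22, with both nitrogens still silylated, to 5-benzyloxy-3-{2,3,5-trimethoxy-4-[5-methoxy-1-(triisopropylsilyl)-1H-indol-3-yl]-6-(triisopropylsilyloxy)phenyl}-1-(triisopropylsilyl)-1H-indole F11.
- TBAF removes the three silyl groups to give 2-(5-benzyloxy-1H-indol-3-yl)-3,4,6-trimethoxy-5-(5-methoxy-1H-indol-3-yl)phenol F12.
- K2CO3 and MeI methylate the single remaining phenol to give 24.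

This costs one step. It also limits the O-versus-N selectivity demanded in step 10 to one hindered phenol.

## Further compounds

F1 | step 8 | 2,5-dichloro-3-(5-methoxy-1H-indol-3-yl)-1,4-benzoquinone | COc1ccc2[nH]cc(C3=C(Cl)C(=O)C=C(Cl)C3=O)c2c1
F2 | step 8 | 2-(5-benzyloxy-1H-indol-3-yl)-3,6-dichloro-5-(5-methoxy-1H-indol-3-yl)-1,4-benzoquinone | COc1ccc2[nH]cc(C3=C(Cl)C(=O)C(c4c[nH]c5ccc(OCc6ccccc6)cc45)=C(Cl)C3=O)c2c1
F3 | step 8 | 2-(5-benzyloxy-1H-indol-3-yl)-3,6-dimethoxy-5-(5-methoxy-1H-indol-3-yl)-1,4-benzoquinone | COc1ccc2[nH]cc(C3=C(OC)C(=O)C(c4c[nH]c5ccc(OCc6ccccc6)cc45)=C(OC)C3=O)c2c1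
F4 | step 8 | 2-(5-benzyloxy-1H-indol-3-yl)-3,6-dimethoxy-5-(5-methoxy-1H-indol-3-yl)benzene-1,4-diol | COc1ccc2[nH]cc(-c3c(OC)c(O)c(-c4c[nH]c5ccc(OCc6ccccc6)cc45)c(OC)c3O)c2c1
F5 | step 4 | 4-hydroxy-2,3-dimethoxy-4-[5-methoxy-1-(triisopropylsilyl)-1H-indol-3-yl]cyclobut-2-en-1-one (racemic) | COC1=C(OC)C(O)(c2cn([Si](C(C)C)(C(C)C)C(C)C)c3ccc(OC)cc23)C1=O
F6 | step 4 | 2,3-dimethoxy-1-[5-methoxy-1-(triisopropylsilyl)-1H-indol-3-yl]cyclobut-2-ene-1,4-diol (racemic diastereomer mixture) | COC1=C(OC)C(O)(c2cn([Si](C(C)C)(C(C)C)C(C)C)c3ccc(OC)cc23)C1O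
F7 | step 4 | 4-hydroxy-2-methoxy-3-[5-methoxy-1-(triisopropylsilyl)-1H-indol-3-yl]cyclobut-2-en-1-one (racemic) | O=C1C(OC)=C(c2cn([Si](C(C)C)(C(C)C)C(C)C)c3ccc(OC)cc23)C1O
F8 | step 7 | 5-benzyloxy-1-(triisopropylsilyl)-1H-indole-3-carbaldehyde | O=Cc1cn([Si](C(C)C)(C(C)C)C(C)C)c2ccc(OCc3ccccc3)cc12
F9 | step 7 | 5-benzyloxy-3-(2,2-dibromoethenyl)-1-(triisopropylsilyl)-1H-indole | BrC(Br)=Cc1cn([Si](C(C)C)(C(C)C)C(C)C)c2ccc(OCc3ccccc3)cc12
F10 | step 7 | lithium [5-benzyloxy-1-(triisopropylsilyl)-1H-indol-3-yl]acetylide | [Li]C#Cc1cn([Si](C(C)C)(C(C)C)C(C)C)c2ccc(OCc3ccccc3)cc12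
F11 | step 9 | 5-benzyloxy-3-{2,3,5-trimethoxy-4-[5-methoxy-1-(triisopropylsilyl)-1H-indol-3-yl]-6-(triisopropylsilyloxy)phenyl}-1-(triisopropylsilyl)-1H-indole | COc1c(-c2cn([Si](C(C)C)(C(C)C)C(C)C)c3ccc(OCc4ccccc4)cc23)c(O[Si](C(C)C)(C(C)C)C(C)C)c(OC)c(-c2cn([Si](C(C)C)(C(C)C)C(C)C)c3ccc(OC)cc23)c1OC
F12 | step 9 | 2-(5-benzyloxy-1H-indol-3-yl)-3,4,6-trimethoxy-5-(5-methoxy-1H-indol-3-yl)phenol | COc1c(-c2c[nH]c3ccc(OCc4ccccc4)cc23)c(O)c(OC)c(-c2c[nH]c3ccc(OC)cc23)c1OC
A1 | alternative 1 | tert-butyl 3-{4-[1-(2,4-dimethoxybenzyl)-5-hydroxy-1H-indol-3-yl]-2,3,5,6-tetramethoxyphenyl}-5-methoxy-1H-indole-1-carboxylate | COc1ccc(Cn2cc(-c3c(OC)c(OC)c(-c4cn(C(=O)OC(C)(C)C)c5ccc(OC)cc45)c(OC)c3OC)c3cc(O)ccc32)c(OC)c1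
A2 | alternative 1 | tert-butyl 3-(4-{(E)-2-[(2,4-dimethoxybenzyl)amino]ethenyl}-2,3,5,6-tetramethoxyphenyl)-5-methoxy-1H-indole-1-carboxylate | COc1ccc(CN/C=C/c2c(OC)c(OC)c(-c3cn(C(=O)OC(C)(C)C)c4ccc(OC)cc34)c(OC)c2OC)c(OC)c1
A3 | alternative 1 | 1,4-benzoquinone | O=C1C=CC(=O)C=C1
A4 | alternative 2 | 2,5-bis(5-benzyloxy-1H-indol-3-yl)-3,6-dihydroxy-1,4-benzoquinone | O=C1C(O)=C(c2c[nH]c3ccc(OCc4ccccc4)cc23)C(=O)C(O)=C1c1c[nH]c2ccc(OCc3ccccc3)cc12
A5 | alternative 2 | methyl 3-(5-benzyloxy-1H-indol-3-yl)-2-oxopropanoate | COC(=O)C(=O)Cc1c[nH]c2ccc(OCc3ccccc3)cc12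
A6 | alternative 3 | 5-benzyloxy-3-[2,3,5,6-tetramethoxy-4-(5-methoxy-1H-indol-3-yl)phenyl]-1H-indole | COc1ccc2[nH]cc(-c3c(OC)c(OC)c(-c4c[nH]c5ccc(OCc6ccccc6)cc45)c(OC)c3OC)c2c1
A7 | alternative 3 | 1-[(E)-1-(4-benzyloxyphenyl)-2-nitroethenyl]-2,3,5,6-tetramethoxy-4-[(E)-1-(4-methoxyphenyl)-2-nitroethenyl]benzene | COc1ccc(/C(=C\[N+](=O)[O-])c2c(OC)c(OC)c(/C(=C/[N+](=O)[O-])c3ccc(OCc4ccccc4)cc3)c(OC)c2OC)cc1
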